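Everything rests on making ring A one carbon too large and shrinking it. The feature exploited is C4 of ring A, a quaternary carbon bearing a methyl group and the one-carbon acid C19, the retron of an epoxide-to-aldehyde rearrangement. The precursor is a trans-fused 6-7 keto ester in which C19 is still a ring atom between C3 and C4 and carries, with C4, a β-epoxide. One Lewis-acid step moves C3 from C19 to C4: the seven-membered ring becomes ring A, C19 is expelled as the axial aldehyde and C4 is set by inversion. The 6-7 skeleton comes from (+)-verbenone by conjugate addition, cyclobutane fragmentation and ring-closing metathesis; C13 is set last by asymmetric conjugate borylation.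

Key step: step 7

Remark on numbering: labdane numbering (C1–C20) is used for every intermediate, and the future carboxyl carbon is called C19 from the start.
Assumption: (1R,5R)-(+)-verbenone is taken as a purchasable compound (it is one allylic oxidation away from (+)-α-pinene).

Step 1
Reactants: 1 (1R,5R)-(+)-verbenone; 2 5-bromopent-1-ene
Product: 4 trimethylsilyl enol ether of the pentenyl adduct, via pent-4-enylmagnesium bromide 3 (not isolated)
Conditions: Mg, THF; then CuBr·SMe2 (10 mol %), HMPA, Me3SiCl, 1, THF, −78 → −40 °C; Et3N, pentane work-up
Reagents that add atoms: chlorotrimethylsilane, C[Si](C)(C)Cl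
Why: Chlorosilane-accelerated, copper-catalysed conjugate addition of a Grignard reagent: the nucleophile reaches the β-carbon only from the face turned away from the gem-dimethyl bridge, which sets C10 (pentenyl trans and C20 methyl cis to the bridge carbon that becomes C4), and the enolate is caught as the only possible, non-bridgehead silyl enol ether (C8–C9).

Step 2
Reactants: 4 trimethylsilyl enol ether; 5 methyl vinyl ketone
Product: 6 bicyclic 1,5-diketone (3-oxobutyl chain at C9)
Conditions: BF3·OEt2, MeOH, CH2Cl2, −78 °C
Reagents that add atoms: none
Why: Mukaiyama–Michael addition: the silyl enol ether can react only at C9 and does so on the face away from the gem-dimethyl bridge (the 9-epi configuration, of no consequence because C9 stays epimerisable until step 9), while methanol takes up the silyl group.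

Step 3
Reactants: 6 bicyclic 1,5-diketone; 7 trimethyl phosphonoacetate
Product: 8 bicyclic keto (E)-enoate
Conditions: NaH, THF, 0 °C → rt; chromatography
Reagents that add atoms: none
Why: Horner–Wadsworth–Emmons olefination: the stabilised phosphonate anion attacks the open methyl ketone and not the flanked bicyclic ketone, and it should favour the E-enoate, the minor Z-isomer being removed by chromatography.

Step 4
Reactants: 8 bicyclic keto (E)-enoate
Product: 10 monocyclic ketone (isopropenyl at C5; 9αH), via enol acetate 9 (not isolated)
Conditions: BF3·OEt2, Zn(OAc)2, Ac2O, CH2Cl2, 0 °C → rt; then K2CO3 (cat.), MeOH, rt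
Reagents that add atoms: none
Why: Lewis-acid cyclobutane fragmentation of a pinan-2-one type ketone: O-acylation triggers cleavage of the C7–C4 bond to the tertiary cation, acetate removes a methyl proton to give the isopropenyl group with C5 and C10 untouched, and carbonate methanolysis of the enol acetate equilibrates C9 to the equatorial side chain (9αH).

Step 5
Reactants: 10 monocyclic ketone
Product: 11 trans-fused 6-7 keto ester (C19=C4 ring alkene)
Conditions: second-generation Grubbs catalyst RuCl2(=CHPh)(PCy3)(H2IMes) (5 mol %), CH2Cl2 (high dilution), reflux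
Reagents that add atoms: none
Why: Ring-closing metathesis: the trans-diequatorial isopropenyl and pentenyl groups close the seven-membered ring C10–C1–C2–C3–C19=C4–C5 with loss of ethene, the conjugated trisubstituted enoate is inert, and no stereocentre is formed.

Step 6
Reactants: 11 trans-fused 6-7 keto ester
Product: 13 4β,19β-epoxide of 11, via bromohydrin 12 (not isolated)
Conditions: NBS, acetone–H2O, 0 °C; then K2CO3, MeOH, rt
Reagents that add atoms: water, O
Why: Bromohydrin formation followed by intramolecular Williamson closure: bromine adds to the only electron-rich alkene on the open α face (the β face is screened by the axial C20 methyl), water opens the bromonium ion anti from the β face, and the alkoxide displaces α-bromide, so that either regiochemistry of opening puts the oxygen on the β face that a peracid would not reach.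

Step 7
Reactants: 13 4β,19β-epoxide
Product: 14 keto aldehyde with ring A in its final size (4α-CH3, 4β-CHO)
Conditions: BF3·OEt2, CH2Cl2, −78 → −40 °C; Et3N quench
Reagents that add atoms: none
Why: BF3 binds the epoxide oxygen and the tertiary C4–O bond ionises while the C3–C19 ring bond shifts from C19 to C4 on the side opposite the leaving oxygen, so that C19 leaves the ring as the aldehyde carbon (Meinwald rearrangement, a semipinacol 1,2-alkyl shift, as known for 1-methylcycloalkene oxides giving 1-methylcycloalkanecarbaldehydes). Ring A is closed by this 1,2-shift (C3–C4 formed, C3–C19 broken, seven- to six-membered) and not by a cyclisation. C4 is the only new stereocentre and is set by inversion: C3 enters on the α face opposite the departing β oxygen, which leaves CHO β (axial, cis to C20) and CH3 α. The step needs ionisation at C4 and not at C19, which is secured by the tertiary against secondary carbon and by relief of the compression between the β oxygen and the C20 methyl group. It also needs the shift of C3 rather than hydride shift or proton loss, which is favoured by the release of cycloheptane strain on forming a chair cyclohexane, by the low temperature and by the non-basic medium. The C8 ketone and the enoate are only complexed reversibly, and C5, C9 and C10 are not touched.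

Step 8
Reactants: 14 keto aldehyde
Product: 15 keto acid (C19 carboxylic acid)
Conditions: NaClO2, NaH2PO4, 2-methylbut-2-ene, t-BuOH–H2O, rt
Reagents that add atoms: sodium chlorite, [Na+].[O-]Cl=O
Why: Pinnick oxidation: chlorous acid oxidises the hindered axial aldehyde without touching the ketone or the enoate, and quaternary C4 cannot epimerise.

Step 9
Reactants: 15 keto acid
Product: 16 agathic acid 15-methyl ester
Conditions: Ph3PCH3Br (3.5 equiv), KOt-Bu (3.3 equiv), THF, 0 → 40 °C; dilute HCl work-up
Reagents that add atoms: methyltriphenylphosphonium bromide, C[P+](c1ccccc1)(c1ccccc1)c1ccccc1.[Br-]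
Why: Wittig methylenation: the first equivalent of base turns the acid into an inert carboxylate, the ylide converts the C8 ketone into the C8=C17 methylene group, and C9 already holds its thermodynamic configuration, so the basic medium cannot scramble it before it is locked.

Step 10
Reactants: 16 agathic acid 15-methyl ester
Product: 17 13-boryl ester (pinacol boronate at C13)
Conditions: B2pin2, CuCl (5 mol %), Josiphos-type ferrocenyl bisphosphine (6 mol %, hand chosen for the 13R series), NaOt-Bu (1.1 equiv), MeOH (2 equiv), THF, rt; dilute HCl work-up
Reagents that add atoms: bis(pinacolato)diboron, CC1(C)OB(OC1(C)C)B1OC(C)(C)C(C)(C)O1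
Why: Copper-catalysed enantioselective conjugate borylation of a β,β-disubstituted enoate: the ligated boryl complex of monovalent copper adds across the geometrically pure E-enoate on the face chosen by the ligand alone (the ring stereocentres are remote), which sets C13, while the isolated C8=C17 alkene is inert and the acid is carried as its sodium salt.

Step 11
Reactants: 17 13-boryl ester
Product: 19 target (13R)-13-hydroxylabd-8(17)-ene-15,19-dioic acid, via hydroxy ester 18 (not isolated)
Conditions: 30 % H2O2, 2 M NaOH, THF–MeOH, 0 °C → rt; then cold dilute HCl to pH 3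
Reagents that add atoms: hydrogen peroxide, OO; sodium hydroxide, [Na+].[OH-]
Why: Alkaline peroxide oxidation of the C–B bond (1,2-metallate shift with retention, giving 13R) followed in the same medium by saponification of the unhindered C15 methyl ester.

Compound list
1 | (1R,5R)-(+)-verbenone, (1R,5R)-4,6,6-trimethylbicyclo[3.1.1]hept-3-en-2-one | CC1=CC(=O)[C@@H]2C[C@H]1C2(C)C | starting material
2 | 5-bromopent-1-ene | C=CCCCBr | starting material
3 | pent-4-enylmagnesium bromide | C=CCCC[Mg]Br | intermediate
4 | 2-(trimethylsilyloxy)-4,6,6-trimethyl-4-(pent-4-enyl)bicyclo[3.1.1]hept-2-ene, pentenyl on the face away from the CMe2 bridge | C=CCCC[C@]1(C)C=C(O[Si](C)(C)C)[C@@H]2C[C@H]1C2(C)C | intermediate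
5 | methyl vinyl ketone | C=CC(C)=O | starting material
6 | 3-(3-oxobutyl)-4,6,6-trimethyl-4-(pent-4-enyl)bicyclo[3.1.1]heptan-2-one, oxobutyl and pentenyl both away from the CMe2 bridge (9-epi) | O=C1[C@@H]2C[C@H]([C@](C)(CCCC=C)[C@@H]1CCC(C)=O)C2(C)C | intermediate
7 | trimethyl phosphonoacetate | COC(=O)CP(=O)(OC)OC | starting material
8 | methyl (E)-3-methyl-5-[2-oxo-4,6,6-trimethyl-4-(pent-4-enyl)bicyclo[3.1.1]hept-3-yl]pent-2-enoate | O=C1[C@@H]2C[C@H]([C@](C)(CCCC=C)[C@@H]1CC/C(C)=C/C(=O)OC)C2(C)C | intermediate
9 | enol acetate (C7=C8–OAc) of the ring-opened ketone, isopropenyl at C5, still 9-epi | CC(=O)OC1=CC[C@@H](C(C)=C)[C@](C)(CCCC=C)[C@@H]1CC/C(C)=C/C(=O)OC | intermediate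
10 | methyl (E)-3-methyl-5-[6-methyl-2-oxo-6-(pent-4-enyl)-5-(prop-1-en-2-yl)cyclohexyl]pent-2-enoate; ring B with 5αH, 10β-CH3, 9αH | O=C1CC[C@@H](C(C)=C)[C@](C)(CCCC=C)[C@H]1CC/C(C)=C/C(=O)OC | intermediate
11 | trans-fused 6-7 keto ester: ring B as in 10, seven-membered ring C10–C1–C2–C3–C19=C4–C5, CH3 (C18) on C4 | O=C1CC[C@@H]2[C@](C)(CCCC=C2C)[C@H]1CC/C(C)=C/C(=O)OC | intermediate
12 | bromohydrin of 11: 4β-OH, 19α-Br | O=C1CC[C@@H]2[C@](C)(CCC[C@@H](Br)[C@]2(C)O)[C@H]1CC/C(C)=C/C(=O)OC | intermediate
13 | 4β,19β-epoxide of 11 | O=C1CC[C@@H]2[C@](C)(CCC[C@@H]3O[C@]23C)[C@H]1CC/C(C)=C/C(=O)OC | intermediate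
14 | methyl (13E)-8,19-dioxo-17-norlabd-13-en-15-oate (4α-CH3, 4β-CHO) | O=C1CC[C@@H]2[C@](C)(CCC[C@]2(C)C=O)[C@H]1CC/C(C)=C/C(=O)OC | intermediate
15 | (13E)-15-methoxy-8,15-dioxo-17-norlabd-13-en-19-oic acid | O=C1CC[C@@H]2[C@](C)(CCC[C@]2(C)C(=O)O)[C@H]1CC/C(C)=C/C(=O)OC | intermediate
16 | agathic acid 15-methyl ester, (13E)-labda-8(17),13-diene-15,19-dioic acid 15-methyl ester | C=C1CC[C@@H]2[C@](C)(CCC[C@]2(C)C(=O)O)[C@H]1CC/C(C)=C/C(=O)OC | intermediate
17 | 15-methyl ester of 13-(4,4,5,5-tetramethyl-1,3,2-dioxaborolan-2-yl)labd-8(17)-ene-15,19-dioic acid, boron on the face later held by OH | C=C1CC[C@@H]2[C@](C)(CCC[C@]2(C)C(=O)O)[C@H]1CC[C@@](C)(B3OC(C)(C)C(C)(C)O3)CC(=O)OC | intermediate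
18 | (13R)-13-hydroxylabd-8(17)-ene-15,19-dioic acid 15-methyl ester | C=C1CC[C@@H]2[C@](C)(CCC[C@]2(C)C(=O)O)[C@H]1CC[C@@](C)(O)CC(=O)OC | intermediate
19 | (13R)-13-hydroxylabd-8(17)-ene-15,19-dioic acid | C=C1CC[C@@H]2[C@](C)(CCC[C@]2(C)C(=O)O)[C@H]1CC[C@@](C)(O)CC(=O)O | target

Total step count: 11. Longest linear sequence: 11 steps (from 1).

Steps most likely to fail

Step 7 (key step). Once the C4–O bond has ionised, hydride migration from C19 or C5, or proton loss from the C18 methyl group, may outrun the shift of the C3–C19 ring bond. The fallback sets out from 11 and comes back at 14. It runs the contraction as a stepwise halohydrin semipinacol with two inversions at C4.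
- Peracid epoxidation of 11 on its open α face gives the α-epoxide F1.
- MgBr2·OEt2 at low temperature opens it at the tertiary carbon with inversion to the trans bromohydrin F2 (4β-Br, 19α-OH).
- Deprotonation with i-PrMgCl and warming lets the bromomagnesium alkoxide contract.
- In its diequatorial conformer the C4–Br bond is anti only to the C3–C19 ring bond, so no hydride can compete.
- The second inversion gives the same C4 configuration as in 14.

Step 6. Bromonium formation may lose its facial preference, or the bromine source may attack allylic or ketone α-positions instead of adding to the alkene. The fallback sets out from 11 and comes back at 13. It inverts the easily made α-epoxide.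
- The α-epoxide F1 (made as above) is hydrolysed with dilute HClO4 in aqueous THF. Water enters at tertiary C4 from the β face and gives the trans diol F3 (4β-OH, 19α-OH).
- Only the secondary 19-hydroxyl group is mesylated (MsCl, Et3N), giving the mesylate F4.
- K2CO3 in MeOH closes the 4β-alkoxide onto C19 with inversion to 13.

Step 4. The tertiary cation may lose the ring proton at C5 (loss of that stereocentre), be captured by acetate, or let the new alkene migrate under the Lewis acid. The fallback sets out from 8 and comes back at 10. It separates cleavage from elimination.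
- Me3SiI (from Me3SiCl and NaI, MeCN, 0 °C) cleaves the cyclobutane with capture of the cation by iodide.
- Aqueous work-up gives the tertiary iodide F5.
- DBU in toluene then performs an E2 elimination at the accessible methyl hydrogens and equilibrates C9, giving 10.

Further compounds
F1 | step 7 | 4α,19α-epoxide of 11 | O=C1CC[C@@H]2[C@](C)(CCC[C@H]3O[C@@]23C)[C@H]1CC/C(C)=C/C(=O)OC
F2 | step 7 | trans bromohydrin, 4β-Br, 19α-OH | O=C1CC[C@@H]2[C@](C)(CCC[C@@H](O)[C@]2(C)Br)[C@H]1CC/C(C)=C/C(=O)OC
F3 | step 6 | trans diol, 4β-OH, 19α-OH | O=C1CC[C@@H]2[C@](C)(CCC[C@@H](O)[C@]2(C)O)[C@H]1CC/C(C)=C/C(=O)OC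
F4 | step 6 | 19α-mesylate of the trans diol | O=C1CC[C@@H]2[C@](C)(CCC[C@@H](OS(C)(=O)=O)[C@]2(C)O)[C@H]1CC/C(C)=C/C(=O)OC
F5 | step 4 | ring-opened ketone with a 2-iodopropan-2-yl group at C5 | O=C1CC[C@@H](C(C)(C)I)[C@](C)(CCCC=C)[C@@H]1CC/C(C)=C/C(=O)OC
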